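**Strategy.** Eschscholtzxanthin is C2-symmetric, and in each half the methyl-bearing C9 sits where the carbonyl carbon of a C13 3-hydroxy-β-ionone would be. Its retro pattern (ring C4=C5, exocyclic C6=C7, C8=C9) is the vinylogous dehydration product of a C9 carbinol. The route therefore forms C9–C10 and C9′–C10′ by twofold 1,2-addition of a dilithiated C14 tetraene-diyne (C10–C10′, made in the flask from a bis-dibromoalkene) to two molecules of (R)-3-silyloxy-β-ionone; the second addition joins the C27 mono-adduct to the second C13 ketone. The C9 hydroxyls then direct trans-reduction of the alkynes and leave, together with H-4, to create the retro dodecaene.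

Key step: step 8

Remarks: Carotenoid numbering is used for the C40 chain and end rings. (4R,6R)-Actinol and (E)-3-methylpent-2-en-4-yn-1-ol are assumed to be purchasable. The ring stereocentre keeps its spatial arrangement from 1 to 16; its descriptor changes from R to S in step 10 only because C4 becomes sp2 and the CIP priorities change.

**Step 1**
Reactants: 1 (4R,6R)-4-hydroxy-2,2,6-trimethylcyclohexan-1-one (actinol)
Product: 2 (4R,6R)-4-[(tert-butyldimethylsilyl)oxy]-2,2,6-trimethylcyclohexan-1-one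
Conditions: TBSCl, imidazole, DMF, rt
Reagents that add atoms: tert-butyldimethylsilyl chloride, CC(C)(C)[Si](C)(C)Cl
Why: Standard silylation of the secondary alcohol masks the future C3 hydroxyl against the bases, hydrides and organolithiums used later.

**Step 2**
Reactants: 2 TBS-actinol
Product: 3 (4R)-4-[(tert-butyldimethylsilyl)oxy]-2,6,6-trimethylcyclohex-1-en-1-yl trifluoromethanesulfonate
Conditions: LDA, THF, –78 → 0 °C; PhNTf2, 0 °C → rt; aq. NH4Cl
Reagents that add atoms: N-phenylbis(trifluoromethanesulfonimide), O=S(=O)(N(c1ccccc1)S(=O)(=O)C(F)(F)F)C(F)(F)F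
Why: The ketone has a single α-hydrogen, so enolate formation and O-triflation can only give the tetrasubstituted enol triflate; the silyloxy stereocentre is not touched.

**Step 3**
Reactants: 3 enol triflate; 4 methyl vinyl ketone
Product: 5 (E)-4-[(4R)-4-[(tert-butyldimethylsilyl)oxy]-2,6,6-trimethylcyclohex-1-en-1-yl]but-3-en-2-one (TBS ether of (R)-3-hydroxy-β-ionone)
Conditions: Pd(OAc)2 (cat.), PPh3, Et3N, DMF, 75 °C
Reagents that add atoms: none
Why: Heck reaction of an alkenyl triflate with an electron-poor alkene should give the (E)-dienone by syn-insertion and syn-β-hydride elimination.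

**Step 4**
Reactants: 6 (E)-3-methylpent-2-en-4-yn-1-ol
Product: 7 (2E,4E)-3-methyl-5-(tributylstannyl)penta-2,4-dien-1-ol
Conditions: Bu3SnH, PdCl2(PPh3)2 (cat.), THF, 0 °C → rt
Reagents that add atoms: tributyltin hydride, CCCC[SnH](CCCC)CCCC
Why: Pd-catalysed syn-hydrostannation of the terminal alkyne of a conjugated enyne places tin on the terminal carbon and should give the (E)-alkenylstannane (future C14=C15).

**Step 5**
Reactants: 7 dienylstannane (2 equiv)
Product: 8 (2E,4E,6E,8E)-3,8-dimethyldeca-2,4,6,8-tetraene-1,10-diol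
Conditions: CuCl (excess), DMF, rt → 60 °C, Ar
Reagents that add atoms: none
Why: Copper(I)-mediated oxidative homocoupling of alkenylstannanes (Sn→Cu transmetalation, then coupling of the alkenylcopper) forms the central C15–C15′ bond with retention of both alkene geometries.

**Step 6**
Reactants: 8 tetraene diol
Product: 9 (2E,4E,6E,8E)-3,8-dimethyldeca-2,4,6,8-tetraenedial
Conditions: MnO2, CH2Cl2, rt
Reagents that add atoms: none
Why: Activated MnO2 oxidises allylic alcohols to enals selectively and should leave the tetraene geometry intact.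

**Step 7**
Reactants: 9 tetraene dial
Product: 10 (3E,5E,7E,9E)-1,1,12,12-tetrabromo-4,9-dimethyldodeca-1,3,5,7,9,11-hexaene
Conditions: CBr4, PPh3, Zn, CH2Cl2, rt; then 9, 0 °C → rt
Reagents that add atoms: carbon tetrabromide, BrC(Br)(Br)Br
Why: Twofold Corey–Fuchs (Ramirez) dibromo-olefination adds C10 and C10′; the zinc variant avoids Ph3PBr2 and HBr, which would attack the polyene.

**Step 8**
Reactants: 10 bis-dibromoalkene; 5 TBS-ionone (2 equiv)
Product: 13 (1E,6E,8E,10E,12E,17E)-1,18-bis[(4R)-4-[(tert-butyldimethylsilyl)oxy]-2,6,6-trimethylcyclohex-1-en-1-yl]-3,7,12,16-tetramethyloctadeca-1,6,8,10,12,17-hexaene-4,14-diyne-3,16-diol (C40 bis-propargylic diol, mixture of C9/C9′ epimers), via dilithium C14 diacetylide 11 (not isolated), via C27 mono-adduct dilithium salt 12 (not isolated)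
Conditions: n-BuLi (4 equiv), THF, –78 → –20 °C; then 5 (2.1 equiv), –78 → 0 °C; aq. NH4Cl
Reagents that add atoms: none
Why: n-BuLi effects Br/Li exchange at each dibromoalkene, α-elimination with 1,2-hydride shift gives the terminal alkyne and a second equivalent deprotonates it, so diacetylide 11 forms in the flask; each acetylide then adds 1,2 to the C9 carbonyl of 5, and the second addition unites the C27 mono-adduct 12 with the second C13 ketone, making the C9–C10 bond. The closest known reaction types are the Corey–Fuchs alkyne synthesis with in-situ electrophile trapping and the ethynylation of β-ionone used in vitamin A chemistry. No ring is closed. The new C9 and C9′ carbinol centres form without control, which is harmless because both become sp2 carbons in step 10; C3 and C3′ are remote and untouched. The step needs 1,2-addition rather than conjugate addition or enolisation of the methyl ketone, and complete reaction at both termini; the hard, weakly basic, sterically small lithium acetylide favours carbonyl attack, and a slight excess of 5 drives the second addition.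

**Step 9**
Reactants: 13 bis-propargylic diol
Product: 14 (1E,4E,6E,8E,10E,12E,14E,17E)-1,18-bis[(4R)-4-[(tert-butyldimethylsilyl)oxy]-2,6,6-trimethylcyclohex-1-en-1-yl]-3,7,12,16-tetramethyloctadeca-1,4,6,8,10,12,14,17-octaene-3,16-diol (C40 bis-allylic diol)
Conditions: Red-Al, THF, 0 °C → rt; aq. Rochelle salt
Reagents that add atoms: none
Why: Alkoxide-directed trans-hydroalumination of propargylic alcohols delivers hydride to C10 (C10′) and, after protonation of the vinylalanate, should give the (E)-C10=C11 and C10′=C11′ alkenes; silyl ethers and isolated polyene units are inert.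

**Step 10**
Reactants: 14 bis-allylic diol
Product: 15 (3S,3′S,6E,6′E)-3,3′-bis[(tert-butyldimethylsilyl)oxy]-4′,5′-didehydro-4,5′-retro-β,β-carotene (eschscholtzxanthin bis-TBS ether)
Conditions: p-TsOH·H2O (cat.), CH2Cl2, –20 → 0 °C, dark; Et3N; then heptane, 70 °C (E/Z equilibration), crystallisation
Reagents that add atoms: none
Why: Acid ionisation of each tertiary, doubly allylic C9–OH gives a polyenyl cation that loses H-4 (H-4′), a twofold vinylogous 1,6-dehydration of the retro-ionylidene (anhydro-vitamin A) type; this shifts the ring-end unsaturation to C4=C5, C6=C7 and C8=C9, and the fully conjugated all-E (6E,6′E) dodecaene is the expected thermodynamic sink.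

**Step 11**
Reactants: 15 bis-TBS ether
Product: 16 eschscholtzxanthin, (3S,3′S,6E,6′E)-4′,5′-didehydro-4,5′-retro-β,β-carotene-3,3′-diol
Conditions: TBAF, THF, 0 °C → rt, dark, Ar
Reagents that add atoms: none
Why: Fluoride desilylation is non-acidic and should therefore free the acid-labile allylic C3 hydroxyls without ionisation or epimerisation.

**Compound list**
1 | (4R,6R)-4-hydroxy-2,2,6-trimethylcyclohexan-1-one (actinol) | C[C@@H]1C[C@@H](O)CC(C)(C)C1=O | starting material
2 | (4R,6R)-4-[(tert-butyldimethylsilyl)oxy]-2,2,6-trimethylcyclohexan-1-one | C[C@@H]1C[C@@H](O[Si](C)(C)C(C)(C)C)CC(C)(C)C1=O | intermediate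
3 | (4R)-4-[(tert-butyldimethylsilyl)oxy]-2,6,6-trimethylcyclohex-1-en-1-yl trifluoromethanesulfonate | CC1=C(OS(=O)(=O)C(F)(F)F)C(C)(C)C[C@H](O[Si](C)(C)C(C)(C)C)C1 | intermediate
4 | methyl vinyl ketone (but-3-en-2-one) | CC(=O)C=C | starting material
5 | (E)-4-[(4R)-4-[(tert-butyldimethylsilyl)oxy]-2,6,6-trimethylcyclohex-1-en-1-yl]but-3-en-2-one | CC1=C(/C=C/C(C)=O)C(C)(C)C[C@H](O[Si](C)(C)C(C)(C)C)C1 | intermediate
6 | (E)-3-methylpent-2-en-4-yn-1-ol | C#C/C(C)=C/CO | starting material
7 | (2E,4E)-3-methyl-5-(tributylstannyl)penta-2,4-dien-1-ol | CCCC[Sn](CCCC)(CCCC)/C=C/C(C)=C/CO | intermediate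
8 | (2E,4E,6E,8E)-3,8-dimethyldeca-2,4,6,8-tetraene-1,10-diol | OC/C=C(C)/C=C/C=C/C(C)=C/CO | intermediate
9 | (2E,4E,6E,8E)-3,8-dimethyldeca-2,4,6,8-tetraenedial | O=C/C=C(C)/C=C/C=C/C(C)=C/C=O | intermediate
10 | (3E,5E,7E,9E)-1,1,12,12-tetrabromo-4,9-dimethyldodeca-1,3,5,7,9,11-hexaene | BrC(Br)=C/C=C(C)/C=C/C=C/C(C)=C/C=C(Br)Br | intermediate
11 | dilithium (3E,5E,7E,9E)-4,9-dimethyldodeca-3,5,7,9-tetraene-1,11-diyne-1,12-diide (not isolated) | [Li]C#C/C=C(C)/C=C/C=C/C(C)=C/C#C[Li] | intermediate
12 | C27 mono-adduct as dilithium salt (C9′ lithium alkoxide, C10 lithium acetylide; not isolated) | [Li]C#C/C=C(C)/C=C/C=C/C(C)=C/C#CC(C)(O[Li])/C=C/C1=C(C)C[C@@H](O[Si](C)(C)C(C)(C)C)CC1(C)C | intermediate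
13 | C40 bis-propargylic diol, (1E,6E,8E,10E,12E,17E)-1,18-bis[(4R)-4-(TBS-oxy)-2,6,6-trimethylcyclohex-1-en-1-yl]-3,7,12,16-tetramethyloctadeca-1,6,8,10,12,17-hexaene-4,14-diyne-3,16-diol | CC1=C(/C=C/C(C)(O)C#C/C=C(C)/C=C/C=C/C(C)=C/C#CC(C)(O)/C=C/C2=C(C)C[C@@H](O[Si](C)(C)C(C)(C)C)CC2(C)C)C(C)(C)C[C@H](O[Si](C)(C)C(C)(C)C)C1 | intermediate
14 | C40 bis-allylic diol, (1E,4E,6E,8E,10E,12E,14E,17E)-1,18-bis[(4R)-4-(TBS-oxy)-2,6,6-trimethylcyclohex-1-en-1-yl]-3,7,12,16-tetramethyloctadeca-1,4,6,8,10,12,14,17-octaene-3,16-diol | CC1=C(/C=C/C(C)(O)/C=C/C=C(C)/C=C/C=C/C(C)=C/C=C/C(C)(O)/C=C/C2=C(C)C[C@@H](O[Si](C)(C)C(C)(C)C)CC2(C)C)C(C)(C)C[C@H](O[Si](C)(C)C(C)(C)C)C1 | intermediate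
15 | eschscholtzxanthin bis-TBS ether, (3S,3′S,6E,6′E)-3,3′-bis(TBS-oxy)-4′,5′-didehydro-4,5′-retro-β,β-carotene | CC1=C[C@@H](O[Si](C)(C)C(C)(C)C)CC(C)(C)\C1=C/C=C(C)/C=C/C=C(C)/C=C/C=C/C(C)=C/C=C/C(C)=C/C=C1/C(C)=C[C@@H](O[Si](C)(C)C(C)(C)C)CC1(C)C | intermediate
16 | eschscholtzxanthin, (3S,3′S,6E,6′E)-4′,5′-didehydro-4,5′-retro-β,β-carotene-3,3′-diol | CC1=C[C@@H](O)CC(C)(C)\C1=C/C=C(C)/C=C/C=C(C)/C=C/C=C/C(C)=C/C=C/C(C)=C/C=C1/C(C)=C[C@@H](O)CC1(C)C | target

**Totals.** 11 steps in all. The longest linear sequence is 8 steps (6 → 7 → 8 → 9 → 10 → 13 → 14 → 15 → 16); the ketone branch (1 → 5) adds 3 steps.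

**Steps most likely to fail**

1. Step 8. Proton transfer from the methyl ketone to the acetylide (enolisation) may outrun carbonyl addition. The poorly soluble dianion may stop at the mono-adduct stage, and carbenoid side reactions may occur on the polyene during alkyne generation.

2. Step 10. Proton loss from the C18, C19 or C20 methyl groups instead of C4 may give cross-conjugated isomers. Once the retro chromophore exists, ionisation of the allylic C3–O bond may cause loss of silanol or epimerisation at C3. Equilibration of 6Z isomers to 6E,6′E may be incomplete. Fallback, from 14, returning at 16: TBAF removes both silyl groups to give the tetraol F1. Ac2O/pyridine acetylates only the secondary C3 hydroxyls and gives the diacetate F2. The allylic acetates resist ionisation, so the dehydration can be run under stronger, fully equilibrating acid (aq. HBr, CH2Cl2, –40 °C) to give eschscholtzxanthin diacetate F3. Methanolysis (K2CO3, MeOH/THF) then gives 16.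

3. Step 5. Slow Sn→Cu transmetalation of the tributylstannane and protodestannylation may give the reduced diene instead of the dimer. Fallback, from 7, returning at 8: half of 7 is converted by iododestannylation (I2, CH2Cl2, 0 °C) into (2E,4E)-5-iodo-3-methylpenta-2,4-dien-1-ol F4. Stille cross-coupling of F4 with the remaining 7 (PdCl2(MeCN)2, DMF, rt) gives 8 with retention of geometry.

**Further compounds**
F1 | step 10 | (1E,4E,6E,8E,10E,12E,14E,17E)-1,18-bis[(4R)-4-hydroxy-2,6,6-trimethylcyclohex-1-en-1-yl]-3,7,12,16-tetramethyloctadeca-1,4,6,8,10,12,14,17-octaene-3,16-diol | CC1=C(/C=C/C(C)(O)/C=C/C=C(C)/C=C/C=C/C(C)=C/C=C/C(C)(O)/C=C/C2=C(C)C[C@@H](O)CC2(C)C)C(C)(C)C[C@H](O)C1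
F2 | step 10 | 3,3′-di-O-acetyl derivative of F1 (tertiary C9/C9′ hydroxyls free) | CC1=C(/C=C/C(C)(O)/C=C/C=C(C)/C=C/C=C/C(C)=C/C=C/C(C)(O)/C=C/C2=C(C)C[C@@H](OC(C)=O)CC2(C)C)C(C)(C)C[C@H](OC(C)=O)C1
F3 | step 10 | eschscholtzxanthin diacetate, (3S,3′S,6E,6′E) | CC1=C[C@@H](OC(C)=O)CC(C)(C)\C1=C/C=C(C)/C=C/C=C(C)/C=C/C=C/C(C)=C/C=C/C(C)=C/C=C1/C(C)=C[C@@H](OC(C)=O)CC1(C)C
F4 | step 5 | (2E,4E)-5-iodo-3-methylpenta-2,4-dien-1-ol | OC/C=C(C)/C=C/I
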